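Raised from 0.10 M in the ochre run to 0.40 M in the grey run, the electrophile charge brought less extra loss than extra charge: in 60.0 min the loss goes from 46.8 mM to 68.0 mM.

| flask | electrophile | free base | gas | remark | time |
|---|---|---|---|---|---|
| ochre | 0.10 M | 0.24 M | 16 mM (held) | run made earlier |  |
| grey | 0.40 M | 0.24 M | 16 mM (held) | run made earlier |  |
| flask | 0.20 M | 0.240 M | 16 mM (held) |  | 1.0 h |

| run | time / min | electrophile / % | target / % |
|---|---|---|---|
| ochre | 5.00 | 97.2 | 2.4 |
| ochre | 8.00 | 94.1 | 4.0 |
| ochre | 12.0 | 91.1 | 6.3 |
| ochre | 20.0 | 83.7 | 12.4 |
| ochre | 40.0 | 67.9 | 24.7 |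
| ochre | 60.0 | 53.2 | 35.8 |
| grey | 4.00 | 98.7 | 1.0 |
| grey | 12.0 | 96.8 | 2.9 |
| grey | 20.0 | 94.5 | 4.6 |
| grey | 30.0 | 91.1 | 6.8 |
| grey | 50.0 | 85.5 | 11.3 |
| grey | 60.0 | 83.0 | 13.0 |

(scatter of a reading: 0.3 percentage points)
- at the start none of the gas is in solution
- the earlier runs do not show how much of nucleophile is bound; that part of a forecast is a guess
- part of the electrophile that has reacted at 1.0 h
- share of the unused nucleophile that is free and not bound as protonated nucleophile, at 1.0 h

A loss that levels off this way can be written as a pace V·E/(E+h), which integrates to a single line for gas and free base as in both runs: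

loss + h·ln(charge/left) = V·time

The last readings of the two runs set both constants, so these readings carry their scatter into both and test nothing:

h = 0.0477 M
V·time = 0.0769 M

This second value is the hourly allowance, the electrophile turned over in the hour once the drag h is paid. In fractions of the flask's charge, the allowance is 38.4% and the drag 23.8%, so the fraction reacted, c, obeys:

c − 23.8%·ln(1 − c) = 38.4%

Putting c for the logarithm gives 31.0%, and that value in the logarithm gives 29.9%.

The ledger of the electrophile, the limiting reagent, follows. At the last readings, target takes 76.5% (ochre) and 76.5% (grey) of the loss, and the rest appears in no reading. For the flask: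

electrophile left: 70.1%
target: 22.9%
unread entry: 7.03%

No reading books bound nucleophile, so fr stays a guess here.

The forecast puts 29.5% reacted, a little below this reckoning, and 72% free, adding “That is a guess.”

The flask gives 29.6% reacted and 5.20% free, with electrophile 70.4%, target 22.7% and isomer of the product 6.96%.

    electrophile + nucleophile → acid set free + target (k = 2.40 /M/min)
    nucleophile + acid set free ⇌ protonated nucleophile, settled at all times (K = 6200 /M)
    acid set free + free base ⇌ salt of the base (K = 6.70 /M, k = 12.0 /M/min)
    gas ⇌ nucleophile, rate k4*(csat - [nucleophile]) (kL = 0.140 /min)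
    target ⇌ isomer of the product (K = 0.310, k = 0.460 /min)

The allowance reckoning stood at 29.9%, and the unread entry is the isomer of the product. At 1.00 h the half-life of nucleophile by its step with the electrophile is 2.1 min in the flask, short against the 1.0 h of the flask's time. The flask then holds 0.00284 M of nucleophile beside 0.0517 M of protonated nucleophile.

With 0.12 M of electrophile, the same allowance is 64.1% of the charge and the drag 39.7%, so the two passes give 45.9%, then 41.8% reacted and 32.0% target. That neighbouring flask gives 42.3% and 32.4%.

(The runs stem from a simulated flask for an exercise.)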